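The earlier runs and the new flask come from a simulation on assumed constants; scatter was added.

Count the ends first, and take equal charges as the zero of the scale.

| flask | first end groups | second end groups | protic impurity | remark | time |
|---|---|---|---|---|---|
| south-west | 10 mM | 10 mM | 0.25 mM | run made earlier |  |
| west | 10 mM | 10 mM | 1 mM | run made earlier |  |
| east | 15 mM | 10 mM | 0.50 mM | run made earlier |  |
| flask | 10 mM | 10.0 mM | 0.500 mM |  | 3.0 h |

- south-west (time / h: links / %, first end groups / %): 0.200: 47.4, 51.9; 0.417: 50.4, 50.6; 1.00: 50.9, 49.3; 2.50: 51.2, 48.9
- west (time / h: links / %, first end groups / %): 0.333: 47.0, 52.5; 0.833: 47.6, 51.5; 1.50: 48.5, 51.5; 2.50: 48.9, 51.2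
- east (time / h: links / %, first end groups / %): 0.667: 39.2, 60.7; 1.33: 39.2, 60.3; 2.00: 40.9, 61.0; 2.50: 39.8, 60.1

(readings scatter by 0.5 percentage points)

1. average number of monomer units in a chain (unreacted monomers counted as chains of one) at 3.0 h
2. part of the first end groups that has reacted at 3.0 h

- each molecule carries two end groups: a chain counts once for every two ends that are left, dead ends included; the units are half of the end groups of the two monomers charged

Units stay as charged and each link removes one chain. So with equal charges, dp is one over one minus the part reacted, the Carothers count, and half reacted gives 2. The question was therefore how far this flask goes.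

I first interpolated between the south-west and west runs, which ended at 51.2% and 48.9% links. But that said nothing of the east run, with its different charge, so I wanted one number for the three runs.

I took links over the product of first ends left and spare second ends, spare meaning charge less impurity less links. The last readings gave 0.226 mM⁻¹ south-west, 0.232 mM⁻¹ west and 0.188 mM⁻¹ east. Their mean, 0.215 mM⁻¹, I called the link quotient. It gave this flask 4.95 mM of links, so 49.5% reacted and dp 1.98.

I doubted it: the three values ran from 0.188 mM⁻¹ to 0.232 mM⁻¹. So I put the east and west values in separately. They gave 4.73 mM and 5.07 mM, which still left dp near 2. West also crept, but by 0.4 percentage points over its last interval, which is within the scatter.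

The forecast said dp 2 and 50% reacted, slightly above my 49.5%: “By 3 h it should be essentially at equilibrium, though west drifted slowly.”

The flask gave dp 2.02 and 50.5% reacted, so the forecast held.

    released group → by-product carried off (k = 0.0210 min⁻¹)
    second end groups + protic impurity → quenched reagent (k = 180 M⁻¹ min⁻¹)
    first end groups + second end groups ⇌ links + released group (K = 1.10, k = 16.0 M⁻¹ min⁻¹)
    second end groups → decomposed reagent (k = 0.0180 min⁻¹)

My spare second ends came to 4.45 mM in this flask. Decomposed reagent at 4.32 mM and second ends left at 0.137 mM add up to 4.45 mM. So the spare ends sat mainly as decomposed reagent, and the quotient is a tally, not a balance constant. Without the way back from links, this flask's dp stood at 4.54, not 2.02.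

With 40 mM of second ends, the quotient gives 8.69 mM of links, so 86.9% reacted and dp 1.53. That neighbour flask computed 84.0% and 1.51.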